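# Proposed total synthesis of CNP0120800.1

## Analysis of the target

Atoms are numbered in the order of the SMILES string: C1, C2 (ethyl), C3, C4, O5, C6(=O7), C8, C9 (methyl), C10, C11, C12, C13, C14, C15, C16, C17 (methyl), C18(=O19), O20, N21, C22, C23, C24, C25, O26, C27, C28(=O29). In this numbering the target is (3S,4S,8S,10R,11S,13R,14R,16R,25R,27S).

- **Ring system.** Ring A is the cyclopentane C3–C4–C10–C11–C27. Ring B is a γ-lactone cis-fused at C4/C10 (O5, C6, C8). Ring C is the δ-lactam N21–C13–C12–C11–C27–C28. Ring D is the seven-membered ring N21–C22–C23–C24–C25–C27–C28. Ring E is the pendant γ-lactone C14–C15–C16–C18–O20.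
- **Bridged amide.** Rings C and D share N21–C28–C27, a 1-azabicyclo[4.3.1]decan-10-one in which the amide carbonyl C28 is the one-atom bridge. The amide cannot be planar, so N21 is amine-like and C28 is an activated acyl group.
- **Ring A stereochemistry.** All five ring A carbons are stereocentres. C2, C12 and C28 lie on one face; O5, C8 and C25 lie on the other. C27 is quaternary and is flanked by C3, C11 and C25.
- **Other stereocentres.** Methyl C9 sits on the concave face of ring B (cis to C10–C11), which is the less stable arrangement. Ring E is cis-2,4-disubstituted. N21 and O20 are syn (threo) across C13–C14. O26 is cis to C11 across ring D.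
- **Sensitive groups.** The twisted amide (hydrolysis, N-protonation); the β-hydroxy carbonyl at C25/C27/C28 (retro-aldol under base); two lactones with epimerisable α-centres, C8 being in its kinetic configuration.
- **What makes it hard.** The bridge has to be closed against amide resonance at a quaternary carbon, and ring A carries five contiguous stereocentres.

## Retrosynthetic reasoning

**28 to 27.** Only the 2-(hydroxymethyl)benzyl group on O26 is removed. It is the opened half of the cyclic acetal used as the electrophile in the key step, and it is a benzylic ether that falls off under neutral hydrogenolysis, which the twisted amide should tolerate.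

**27 to 25 (key disconnection, C27–C25).** Cutting the bond between quaternary C27 and carbinol C25 opens ring D and returns a planar, ordinary cis-fused lactam 25. This is preferred to cutting N21–C28 or N21–C22, because those cuts keep the quaternary centre and leave a medium ring or a second N–C bond to be forged on a non-nucleophilic amide nitrogen. Forward, C27 (as the lactam enol silane in 26) must attack an oxocarbenium ion at C25 that hangs from N21 and is released by opening the cyclic acetal. That one bond closes ring D, twists the amide, makes the quaternary centre and sets C25.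

**25 to 21 and 24 (N21–C22); 24 to 22 and 23.** The four-carbon chain C22–C25 is attached by N-alkylation of the secondary lactam 21 with the chloro acetal 24. The lactam N–H is the most acidic site of 21. The acetal 24 is a 1,5-dihydro-3H-2,4-benzodioxepine, made by exchanging both methoxy groups of the commercial dimethyl acetal 22 for the single diol 23. Either oxygen of this cyclic acetal, once it stays on C25, is a hydrogenolysable benzylic ether.

**21 to 20 to 18 (C15=C16 reduction; N21–C28).** Ring E is carried as a butenolide and hydrogenated anti to C13 (cis-lactone). Ring C is an unstrained six-membered lactam that closes once the amine of 18 is freed.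

**18 to 15 and 17 (C13–C14).** A vinylogous Mannich reaction joins the complete ring E carbon set (17) to an N-sulfinyl imine 15. The sulfinyl auxiliary from 14 controls C13; C14 follows from the threo preference.

**15 to 13 to 11 to 10 to 8 to 7 (C28).** The aldehyde C13 comes from ozonolysis of an allyl group. C28 is added to the ring A ketone of 7 by methoxymethylenation and oxidation. The same oxidation turns the lactol ether into lactone B.

**7 to 5 and 6 (C8–C10 and C11–C12).** A radical cyclisation–allylation cascade on the enone 5 forms ring B cis-fused from the C4 oxygen tether, and traps the C11 radical with the stannane 6 on the opposite face. C10, C11 and C8 are set from C4.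

**5 to 3 and 4; 3 to 2 to 1.** Ring A itself, with C3/C4 trans, comes from dearomatisation of the furan ring of 1 by Piancatelli rearrangement. Kinetic resolution supplies the absolute configuration.

## Alternatives that were turned down

**Alternative 1: amide bond N21–C28 (the textbook cut).** Forward: transannular lactamisation of the nine-membered amino acid A1. Turned down because A1 contains a nine-membered azacycle fused to ring A around the quaternary C27. It needs a medium-ring closure at high dilution and protection of N21 and O26. The quaternary centre and C25 must still be made separately, and the final acylation joins a hindered secondary amine to a neopentyl carboxyl group while forming a non-planar amide.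

**Alternative 2: nitrogen insertion (N21–C28 and N21–C22).** Forward: intramolecular Schmidt reaction of the azido spiroketone A2, with C22 migrating from C28 to nitrogen. Turned down on stereoelectronic grounds.
- Migration of C22 requires the azidohydrin chair in which the diazonium group is axial and anti to C22.
- In that chair the diazonium group is syn-axial to C3, and the ethyl group on C3 (cis to C28 on ring A) sits over exactly this face.
- With the diazonium group equatorial, the quaternary C27 migrates instead, which should give the fused pyrrolo-azepinone A3.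
- A2 also needs a spiro[4.5]decanone with all ten stereocentres in place.

**Alternative 3: biomimetic skeletal rearrangement.** Forward: semipinacol 1,2-shift of C11 from C28 to C27 in the epoxy carbinolamine A4, which ring-contracts a cyclohexane to ring A and creates the lactam carbonyl. Turned down because A4 is a pentacycle as complex as the target, so nothing is simplified. In addition, migration anti to the breaking epoxide C–O bond should place O26 trans to C11 on ring D, which is the C25 epimer.

Key step: step 16

Assumption: the lipase in step 2 acetylates the (4R,5S)-enantiomer of 2 faster, so that the wanted (4S,5R)-alcohol 3 is the unreacted enantiomer.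

Remark: C27 is epimerisable in 9–25 and is drawn with its carbonyl substituent cis to C12; either epimer converges in step 16, where C27 becomes sp2.

## Route

Step 1
Reactants: 1 1-(furan-2-yl)propan-1-ol (racemic)
Product: 2 rac-trans-5-ethyl-4-hydroxycyclopent-2-en-1-one
Conditions: ZnCl2 (1.5 equiv), dioxane/H2O (pH 5–6), 90 °C
Reagents that add atoms: water, O
Why: Piancatelli rearrangement: ionisation of the furylcarbinol, addition of water to the furan, ring opening and conrotatory 4π electrocyclisation of the pentadienyl cation should give the trans-4-hydroxy-5-alkylcyclopentenone. The furan is converted into ring A with the trans C3/C4 relationship of the target.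

Step 2
Reactants: 2 rac-trans-5-ethyl-4-hydroxycyclopent-2-en-1-one
Product: 3 (4S,5R)-5-ethyl-4-hydroxycyclopent-2-en-1-one
Conditions: Burkholderia cepacia lipase, vinyl acetate, t-BuOMe, 30 °C, stopped near 52 % conversion; chromatography
Reagents that add atoms: none
Why: Lipase-catalysed kinetic resolution by enantioselective acetylation of a secondary allylic alcohol. It fixes the absolute configuration of C3 and C4 (target numbering), from which the ring A and ring B centres follow by substrate control.

Step 3
Reactants: 3 (4S,5R)-5-ethyl-4-hydroxycyclopent-2-en-1-one; 4 ethyl prop-1-enyl ether (E/Z mixture)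
Product: 5 (4S,5R)-4-(2-bromo-1-ethoxypropoxy)-5-ethylcyclopent-2-en-1-one (mixture at the two side-chain centres)
Conditions: N-bromosuccinimide, CH2Cl2, −40 to 0 °C
Reagents that add atoms: N-bromosuccinimide, O=C1CCC(=O)N1Br
Why: Bromoetherification of the enol ether with the alcohol gives the mixed bromoacetal. The electron-poor enone alkene is inert, and both new centres are destroyed later (radical at C8, carbonyl at C6).

Step 4
Reactants: 5 (4S,5R)-4-(2-bromo-1-ethoxypropoxy)-5-ethylcyclopent-2-en-1-one; 6 allyltributylstannane
Product: 7 4-allyl-2-ethoxy-6-ethyl-3-methylhexahydro-2H-cyclopenta[b]furan-5-one (cis-fused; allyl trans to the furan ring; methyl on the concave face; epimers at the acetal carbon)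
Conditions: AIBN (0.2 equiv, in portions), PhH, 80 °C, 0.02 M, 4 equiv of 6
Reagents that add atoms: none
Why: Ueno–Stork 5-exo-trig cyclisation of the C8 radical onto the enone β-carbon C10 can only give the cis-fused ring B. The resulting α-keto radical at C11 is allylated by 6 (Keck allylation) on the convex face, trans to C8. A chair-like transition state should place methyl C9 cis to C10–C11; any C8 epimer converges in step 16.

Step 5
Reactants: 7 4-allyl-2-ethoxy-6-ethyl-3-methylhexahydro-2H-cyclopenta[b]furan-5-one
Product: 8 4-allyl-2-ethoxy-6-ethyl-5-(methoxymethylidene)-3-methylhexahydro-2H-cyclopenta[b]furan (E/Z mixture)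
Conditions: Ph3P(CH2OMe)Cl, KN(SiMe3)2, THF, −78 to 0 °C; then 7, 0 °C to rt
Reagents that add atoms: (methoxymethyl)triphenylphosphonium chloride, COC[P+](c1ccccc1)(c1ccccc1)c1ccccc1.[Cl-]
Why: Wittig methoxymethylenation adds C28 to the ring A ketone. The two α-centres (C3, C11) are already in their more stable trans arrangements, so reversible enolisation by the ylide should not erode them.

Step 6
Reactants: 8 4-allyl-2-ethoxy-6-ethyl-5-(methoxymethylidene)-3-methylhexahydro-2H-cyclopenta[b]furan
Product: 10 4-allyl-6-ethyl-3-methyl-2-oxohexahydro-2H-cyclopenta[b]furan-5-carboxylic acid, via aldehyde lactol 9 (not isolated)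
Conditions: CrO3, H2SO4, H2O, acetone, 0 °C
Reagents that add atoms: water, O
Why: Jones oxidation: the aqueous acid hydrolyses the enol ether and the lactol ether, and hexavalent chromium oxidises the aldehyde to the acid and the lactol to lactone B in one operation. The terminal alkene and C8 are not touched.

Step 7
Reactants: 10 4-allyl-6-ethyl-3-methyl-2-oxohexahydro-2H-cyclopenta[b]furan-5-carboxylic acid
Product: 11 methyl 4-allyl-6-ethyl-3-methyl-2-oxohexahydro-2H-cyclopenta[b]furan-5-carboxylate
Conditions: Me3SiCHN2, PhMe/MeOH (4:1), 0 °C
Reagents that add atoms: (trimethylsilyl)diazomethane, C[Si](C)(C)C=[N+]=[N-]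
Why: Base-free methyl ester formation, so that the kinetic C8 configuration is not exposed to base.

Step 8
Reactants: 11 methyl 4-allyl-6-ethyl-3-methyl-2-oxohexahydro-2H-cyclopenta[b]furan-5-carboxylate
Product: 13 methyl 6-ethyl-3-methyl-2-oxo-4-(2-oxoethyl)hexahydro-2H-cyclopenta[b]furan-5-carboxylate, via ozonide 12 (not isolated)
Conditions: O3, CH2Cl2, −78 °C; then PPh3, −78 °C to rt
Reagents that add atoms: ozone, [O-][O+]=O
Why: Ozonolysis of the only alkene with reductive work-up unveils the C13 aldehyde.

Step 9
Reactants: 13 methyl 6-ethyl-3-methyl-2-oxo-4-(2-oxoethyl)hexahydro-2H-cyclopenta[b]furan-5-carboxylate; 14 (S)-2-methylpropane-2-sulfinamide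
Product: 15 (S,E)-N-sulfinyl aldimine of 13
Conditions: CuSO4 (anhydrous), CH2Cl2, rt
Reagents that add atoms: none
Why: Mild Lewis-acid-mediated condensation to the N-tert-butanesulfinyl imine. CuSO4 is chosen over a titanium alkoxide to avoid transesterification and epimerisation.

Step 10
Reactants: 16 3-methylfuran-2(5H)-one
Product: 17 triisopropyl[(3-methylfuran-2-yl)oxy]silane
Conditions: i-Pr3SiOTf, Et3N, CH2Cl2, 0 °C
Reagents that add atoms: triisopropylsilyl trifluoromethanesulfonate, CC(C)[Si](C(C)C)(C(C)C)OS(=O)(=O)C(F)(F)F
Why: Soft enolisation and O-silylation of the butenolide gives the 2-silyloxyfuran, which carries all carbons of ring E and is nucleophilic at C5 (C14 of the target).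

Step 11
Reactants: 15 (S,E)-N-sulfinyl aldimine of 13; 17 triisopropyl[(3-methylfuran-2-yl)oxy]silane
Product: 18 N-sulfinyl δ-amino butenolide (C13 R, C14 R in target numbering)
Conditions: Me3SiOTf (0.2 equiv), CH2Cl2, −78 °C; aq. NaHCO3
Reagents that add atoms: none
Why: Vinylogous Mukaiyama–Mannich reaction through an open transition state. The furan should add to the imine face opposite the tert-butyl group (S=O syn to C=N), which for the (S)-auxiliary gives 13R. The usual threo preference of silyloxyfuran additions sets 14R.

Step 12
Reactants: 18 N-sulfinyl δ-amino butenolide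
Product: 20 cis-fused tricyclic NH lactam carrying the butenolide at C13, via amine hydrochloride 19 (not isolated)
Conditions: HCl (4 M in dioxane), MeOH, 0 °C; evaporate; then aq. NaHCO3/CH2Cl2, rt to 40 °C
Reagents that add atoms: none
Why: Acidolysis of the N–S bond, then 6-exo-trig lactamisation of the free amine onto the C28 methyl ester closes ring C. Only bicarbonate is used, so that the butenolide γ-centre C14 is not epimerised.

Step 13
Reactants: 20 cis-fused tricyclic NH lactam carrying the butenolide at C13
Product: 21 tricyclic NH lactam with saturated cis-lactone E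
Conditions: H2 (1 atm), Pd/C (10 wt%), EtOAc, rt
Reagents that add atoms: none
Why: Heterogeneous hydrogenation of the butenolide from the face opposite the C13 substituent should give the cis-2,4-disubstituted lactone (16R).

Step 14
Reactants: 22 4-chloro-1,1-dimethoxybutane; 23 1,2-phenylenedimethanol (benzene-1,2-dimethanol)
Product: 24 3-(3-chloropropyl)-1,5-dihydro-3H-2,4-benzodioxepine
Conditions: pyridinium p-toluenesulfonate (5 mol%), PhMe, 60 °C, 5 Å molecular sieves
Reagents that add atoms: none
Why: Acid-catalysed transacetalisation driven by removal of methanol, in which one molecule of the diol replaces both methoxy groups and closes the seven-membered cyclic acetal. This acetal is chosen because whichever oxygen stays on C25 after the key step is a benzylic ether oxygen, so O26 can be freed under neutral conditions.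

Step 15
Reactants: 21 tricyclic NH lactam with saturated cis-lactone E; 24 3-(3-chloropropyl)-1,5-dihydro-3H-2,4-benzodioxepine
Product: 25 N-[3-(1,5-dihydro-3H-2,4-benzodioxepin-3-yl)propyl] lactam
Conditions: NaH, DMF, 0 °C; then 24, NaI (0.2 equiv), 45 °C
Reagents that add atoms: none
Why: N-alkylation of the lactam sodium salt (Finkelstein activation of the chloride); the cyclic acetal is inert to base. The lactam N–H is the most acidic site, and any erosion at C8 or C16 by the amidate is reset in step 16.

Step 16
Reactants: 25 N-[3-(1,5-dihydro-3H-2,4-benzodioxepin-3-yl)propyl] lactam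
Product: 27 O26-[2-(hydroxymethyl)benzyl] ether of the target, via tris(trimethylsilyl) ketene acetal 26 (not isolated)
Conditions: LiN(i-Pr)2 (3.5 equiv), Me3SiCl (4 equiv), THF, −78 to −20 °C; evaporate, pentane, filter; then Me3SiOTf (0.2 equiv), CH2Cl2 (0.005 M), −78 to −40 °C; aq. NaHCO3, 0 °C; then AcOH/NaOAc buffer (pH 5), THF/H2O, 0 °C
Reagents that add atoms: none
Why: Proposed new method: a bridging intramolecular Mukaiyama aldol addition to a cyclic acetal, in which full enolisation and silylation gives 26, Me3SiOTf opens the seven-membered benzodioxepine acetal to an O-benzylic oxocarbenium ion at C25 whose second oxygen is held back as a silyl ether on the aryl arm, and the lactam-derived ketene N,O-acetal (C27=C28), the most nucleophilic of the three enol silanes and the only one that can reach C25 through a ring smaller than nine, should capture that ion in a 7-(enolendo)-exo-trig closure of ring D that creates the C27–C25 bond, the quaternary centre and the twisted N21–C28 amide at once; the closest known reactions are the Me3SiOTf-catalysed ring-opening addition of enol silanes and silyl ketene N,O-acetals to cyclic and acyclic acetals and the formation of 1-azabicyclo[4.3.1]decan-10-ones by closing other bonds of the bridge (Schmidt insertion, transannular amidation, olefin metathesis), whereas closure at the α-carbon has not been shown. The cost of pyramidalising N21 is paid in an early transition state, and loss of the silyl group from the C28 silyloxycarbenium ion to triflate makes the C–C bond formation irreversible, which a base-mediated aldol of this strained β-hydroxy amide would not be. C27 is attacked on the face syn to H3, H11 and H13, because C2, C12 and the pseudo-axial lactone E on C13 cover the other face and the N21 tether can only fold towards the open one; this puts C25 on the ring B face of ring A and keeps the cis A/C junction. C25 is set in an open transition state in which the tether holds C24 gauche to C28 on the N21 side and the benzylic ether oxygen turns away from the silyloxy group (antiperiplanar to C27=C28), which corresponds to 25R. On work-up the two spectator lactone enol silanes are protonated from their open faces: the convex face of ring B, so that methyl C9 ends on the concave face whatever the C8 ratio from step 4, and the face of ring E anti to C13, so that the cis-lactone is kept; the pH 5 buffer hydrolyses the primary silyl ether on the aryl arm. The selectivities needed are lactam over lactone enol silane and C–C bond formation over reclosure of the acetal or oligomerisation; nucleophilicity, ring size and high dilution are expected to secure them.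

Step 17
Reactants: 27 O26-[2-(hydroxymethyl)benzyl] ether of the target
Product: 28 CNP0120800.1
Conditions: H2 (1 atm), Pd(OH)2/C, EtOAc, rt
Reagents that add atoms: none
Why: Neutral hydrogenolysis of the benzylic C–O bond of the ether frees O26 without acid or base, so the twisted amide, the retro-aldol-prone β-hydroxy amide and the kinetic C8 centre should survive.

## Compound list

1 | 1-(furan-2-yl)propan-1-ol (racemic) | CCC(O)c1ccco1 | starting material
2 | rac-trans-5-ethyl-4-hydroxycyclopent-2-en-1-one (one enantiomer drawn) | CC[C@@H]1[C@@H](O)C=CC1=O | intermediate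
3 | (4S,5R)-5-ethyl-4-hydroxycyclopent-2-en-1-one | CC[C@@H]1[C@@H](O)C=CC1=O | intermediate
4 | ethyl prop-1-enyl ether (E/Z mixture) | CC=COCC | starting material
5 | (4S,5R)-4-(2-bromo-1-ethoxypropoxy)-5-ethylcyclopent-2-en-1-one | CC[C@@H]1[C@@H](OC(OCC)C(C)Br)C=CC1=O | intermediate
6 | allyltributylstannane | C=CC[Sn](CCCC)(CCCC)CCCC | starting material
7 | 4-allyl-2-ethoxy-6-ethyl-3-methylhexahydro-2H-cyclopenta[b]furan-5-one | CC[C@@H]1[C@H]2OC(OCC)[C@@H](C)[C@H]2[C@H](CC=C)C1=O | intermediate
8 | 5-(methoxymethylidene) enol ether of 7 | CC[C@@H]1[C@H]2OC(OCC)[C@@H](C)[C@H]2[C@H](CC=C)C1=COC | intermediate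
9 | aldehyde lactol (4-allyl-6-ethyl-2-hydroxy-3-methylhexahydro-2H-cyclopenta[b]furan-5-carbaldehyde) | CC[C@@H]1[C@H]2OC(O)[C@@H](C)[C@H]2[C@H](CC=C)[C@@H]1C=O | intermediate
10 | 4-allyl-6-ethyl-3-methyl-2-oxohexahydro-2H-cyclopenta[b]furan-5-carboxylic acid | CC[C@@H]1[C@H]2OC(=O)[C@@H](C)[C@H]2[C@H](CC=C)[C@@H]1C(O)=O | intermediate
11 | methyl ester of 10 | CC[C@@H]1[C@H]2OC(=O)[C@@H](C)[C@H]2[C@H](CC=C)[C@@H]1C(=O)OC | intermediate
12 | ozonide (1,2,4-trioxolane) of 11 | CC[C@@H]1[C@H]2OC(=O)[C@@H](C)[C@H]2[C@H](CC3OCOO3)[C@@H]1C(=O)OC | intermediate
13 | methyl 6-ethyl-3-methyl-2-oxo-4-(2-oxoethyl)hexahydro-2H-cyclopenta[b]furan-5-carboxylate | CC[C@@H]1[C@H]2OC(=O)[C@@H](C)[C@H]2[C@H](CC=O)[C@@H]1C(=O)OC | intermediate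
14 | (S)-2-methylpropane-2-sulfinamide | CC(C)(C)[S@](=O)N | starting material
15 | (S,E)-N-tert-butanesulfinyl aldimine of 13 | CC[C@@H]1[C@H]2OC(=O)[C@@H](C)[C@H]2[C@H](C/C=N/[S@@](=O)C(C)(C)C)[C@@H]1C(=O)OC | intermediate
16 | 3-methylfuran-2(5H)-one | CC1=CCOC1=O | starting material
17 | triisopropyl[(3-methylfuran-2-yl)oxy]silane | Cc1ccoc1O[Si](C(C)C)(C(C)C)C(C)C | intermediate
18 | N-sulfinyl δ-amino butenolide (13R,14R) | CC[C@@H]1[C@H]2OC(=O)[C@@H](C)[C@H]2[C@H](C[C@H]([C@H]3C=C(C)C(=O)O3)N[S@@](=O)C(C)(C)C)[C@@H]1C(=O)OC | intermediate
19 | amine hydrochloride from 18 | CC[C@@H]1[C@H]2OC(=O)[C@@H](C)[C@H]2[C@H](C[C@H]([C@H]3C=C(C)C(=O)O3)N)[C@@H]1C(=O)OC.Cl | intermediate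
20 | cis-fused tricyclic NH lactam with butenolide at C13 | CC[C@@H]1[C@H]2OC(=O)[C@@H](C)[C@H]2[C@@H]2C[C@H]([C@H]3C=C(C)C(=O)O3)NC(=O)[C@H]12 | intermediate
21 | tricyclic NH lactam with saturated cis-lactone E | CC[C@@H]1[C@H]2OC(=O)[C@@H](C)[C@H]2[C@@H]2C[C@H]([C@H]3C[C@@H](C)C(=O)O3)NC(=O)[C@H]12 | intermediate
22 | 4-chloro-1,1-dimethoxybutane | COC(CCCCl)OC | starting material
23 | 1,2-phenylenedimethanol (benzene-1,2-dimethanol) | OCc1ccccc1CO | starting material
24 | 3-(3-chloropropyl)-1,5-dihydro-3H-2,4-benzodioxepine | ClCCCC1OCc2ccccc2CO1 | intermediate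
25 | N-[3-(1,5-dihydro-3H-2,4-benzodioxepin-3-yl)propyl] lactam | CC[C@@H]1[C@H]2OC(=O)[C@@H](C)[C@H]2[C@@H]2C[C@H]([C@H]3C[C@@H](C)C(=O)O3)N(CCCC3OCc4ccccc4CO3)C(=O)[C@H]12 | intermediate
26 | tris(trimethylsilyl) ketene acetal of 25 (lactam N,O-acetal and both lactone O,O-acetals) | CC[C@@H]1[C@H]2OC(O[Si](C)(C)C)=C(C)[C@H]2[C@@H]2C[C@H]([C@H]3CC(C)=C(O[Si](C)(C)C)O3)N(CCCC3OCc4ccccc4CO3)C(O[Si](C)(C)C)=C12 | intermediate
27 | O26-[2-(hydroxymethyl)benzyl] ether of the target | CC[C@@H]1[C@H]2OC(=O)[C@@H](C)[C@H]2[C@@H]2C[C@H]([C@H]3C[C@@H](C)C(=O)O3)N3CCC[C@@H](OCc4ccccc4CO)[C@@]12C3=O | intermediate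
28 | CNP0120800.1 | CC[C@@H]1[C@H]2OC(=O)[C@@H](C)[C@H]2[C@@H]2C[C@H]([C@H]3C[C@@H](C)C(=O)O3)N3CCC[C@@H](O)[C@@]12C3=O | target

## Step count and least certain steps

Total step count: 17. Longest linear sequence: 15 (steps 1–9, 11–13, 15–17).

**Step 16 (key step).** Most likely failure: ring closure loses to reclosure of the cyclic acetal, to intermolecular addition or to simple hydrolysis of the enol silanes, because the nitrogen must pyramidalise for the tether to reach C27. Stereochemical leakage at C25 is the second concern. Fallback with known chemistry, setting out from 21 and returning at 28: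
- N-allylation (NaH, allyl bromide, DMF) gives the N-allyl lactam F1.
- LiN(i-Pr)2 (3.3 equiv), THF, −78 °C, then acrolein (1 equiv) gives the aldol adduct F2. The amide enolate is the most reactive of the three enolates; the closed chair transition state with the enolate oxygen cis to C3 should give the same C25 configuration; the lactone enolates are reprotonated on quench.
- Ring-closing metathesis with second-generation Grubbs catalyst (PhMe, 80 °C, 1 mM) closes ring D remote from the amide to give the bridged alkene F3.
- Diimide reduction (KO2CN=NCO2K, AcOH), used because the allylic N21–C22 bond is at risk under hydrogenation, gives 28.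

**Step 4.** Most likely failure: the C8 radical or the C11 α-keto radical is reduced or allylated out of sequence, and the methyl selectivity at C8 is low. Fallback from 5, returning at 7: reductive Ueno–Stork cyclisation with Bu3SnH/AIBN gives the bicyclic ketone F4. Kinetic deprotonation at the less substituted α-carbon C11 (LiN(i-Pr)2, −78 °C) and allyl bromide then alkylate trans to the ring B bond.

**Step 11.** Most likely failure: wrong facial sense, or low threo selectivity, in the addition to the sulfinyl imine.

**Step 2.** Most likely failure: poor or reversed enantiomer discrimination by the lipase, because the ethyl group next to the carbinol changes the relative size of the two flanks. Fallback from 2, returning at 18: carry racemic material through steps 3–9 and 11. Since 14 controls C13 and C14, the enantiomeric cores give 18 and the diastereomeric sulfinamide F5, which are separated by chromatography.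

**Step 5.** Most likely failure: enolisation of the hindered ketone, flanked by two α-branches, instead of olefination. Fallback from 7, returning at 10: Corey–Chaykovsky epoxidation (Me3S+ I−, KN(SiMe3)2, THF) gives the spiro-epoxide F6. Meinwald rearrangement (BF3·OEt2, CH2Cl2, −78 °C) gives the aldehyde F7, which enters the Jones oxidation of step 6.

## Further compounds

F1 | step 16 | N-allyl lactam | CC[C@@H]1[C@H]2OC(=O)[C@@H](C)[C@H]2[C@@H]2C[C@H]([C@H]3C[C@@H](C)C(=O)O3)N(CC=C)C(=O)[C@H]12
F2 | step 16 | aldol adduct (C27 quaternary, C25 allylic alcohol) | CC[C@@H]1[C@H]2OC(=O)[C@@H](C)[C@H]2[C@@H]2C[C@H]([C@H]3C[C@@H](C)C(=O)O3)N(CC=C)C(=O)[C@]12[C@H](O)C=C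
F3 | step 16 | bridged alkene (23,24-didehydro target) | CC[C@@H]1[C@H]2OC(=O)[C@@H](C)[C@H]2[C@@H]2C[C@H]([C@H]3C[C@@H](C)C(=O)O3)N3CC=C[C@@H](O)[C@@]12C3=O
F4 | step 4 | 2-ethoxy-6-ethyl-3-methylhexahydro-2H-cyclopenta[b]furan-5-one | CC[C@@H]1[C@H]2OC(OCC)[C@@H](C)[C@H]2CC1=O
F5 | step 2 | diastereomer of 18 from the enantiomeric core | CC[C@H]1[C@@H]2OC(=O)[C@H](C)[C@@H]2[C@@H](C[C@H]([C@H]3C=C(C)C(=O)O3)N[S@@](=O)C(C)(C)C)[C@H]1C(=O)OC
F6 | step 5 | spiro-epoxide of 7 | CC[C@@H]1[C@H]2OC(OCC)[C@@H](C)[C@H]2[C@H](CC=C)C11CO1
F7 | step 5 | 4-allyl-2-ethoxy-6-ethyl-3-methylhexahydro-2H-cyclopenta[b]furan-5-carbaldehyde | CC[C@@H]1[C@H]2OC(OCC)[C@@H](C)[C@H]2[C@H](CC=C)C1C=O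
A1 | alternative 1 | nine-membered amino acid (N21–C28 seco acid) | CC[C@@H]1[C@H]2OC(=O)[C@@H](C)[C@H]2[C@@H]2C[C@H]([C@H]3C[C@@H](C)C(=O)O3)NCCC[C@@H](O)[C@@]12C(O)=O
A2 | alternative 2 | azido spiro[4.5]decanone | CC[C@@H]1[C@H]2OC(=O)[C@@H](C)[C@H]2[C@H](C[C@H]([C@H]3C[C@@H](C)C(=O)O3)N=[N+]=[N-])[C@]11C(=O)CCC[C@H]1O
A3 | alternative 2 | fused pyrrolo-azepinone (N21 bonded to C27) | CC[C@@H]1[C@H]2OC(=O)[C@@H](C)[C@H]2[C@@H]2C[C@H]([C@H]3C[C@@H](C)C(=O)O3)N3C(=O)CCC[C@@H](O)[C@@]123
A4 | alternative 3 | epoxy carbinolamine (configuration at C25, C27, C28 open) | CC[C@@H]1[C@H]2OC(=O)[C@@H](C)[C@H]2[C@@H]2C[C@H]([C@H]3C[C@@H](C)C(=O)O3)N3CCCC4OC14C23O
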